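The flavanone is reached from its flavone, and the plan rests on cutting pyranone ring C at its ketone. C4 carries only oxygen and links C4a of ring A to C3, while O1 is bound to the adjacent C8a. Ring C can therefore be made in one palladium-catalysed operation from a fully substituted ortho-iodophenol, carbon monoxide and 6-ethynyl-2,2-dimethylchromene, which forms C4a–C4, C4–C3 and O1–C2. The iodophenol bears both prenyl groups, two MOM ethers and one free hydroxyl next to iodine, all placed by directed lithiation or sterically governed C–H borylation. Copper hydride reduction then sets (2S) and acid frees the phenols.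

Key step: step 11

Remark on the chemistry: the tetrahydropyranyl compounds 8 to 12 are racemic at the acetal carbon, which is removed in step 7; the ligand antipode that gives (2S) in step 12 has to be confirmed on a test scale, and the route is written with (S)-DTBM-SEGPHOS.

Step 1
Reactants: 1 resorcinol (benzene-1,3-diol)
Product: 2 1,3-bis(methoxymethoxy)benzene
Conditions: NaH (2.4 equiv), MOMCl (2.3 equiv), DMF, 0 °C to rt
Reagents that add atoms: chloromethyl methyl ether (MOMCl), COCCl
Why: Williamson-type O-alkylation of both sodium phenoxides with the chloromethyl ether should give the bis(formaldehyde acetal), whose two MOM groups direct the later lithiations and end up on O5 and O7.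

Step 2
Reactants: 2 1,3-bis(methoxymethoxy)benzene; 3 1-bromo-3-methylbut-2-ene (prenyl bromide)
Product: 5 1,3-bis(methoxymethoxy)-2-(3-methylbut-2-en-1-yl)benzene, via aryllithium 4 (not isolated)
Conditions: n-BuLi (1.1 equiv), THF, 0 °C to rt; then CuBr·SMe2 (10 mol %), 3 (1.2 equiv), −78 °C to rt
Reagents that add atoms: none
Why: Directed ortho-metalation removes the hydrogen between the two chelating MOM oxygens, and copper-catalysed SN2 allylation of the aryllithium at the primary carbon of 3 should give the linear prenyl group on the carbon that becomes C6.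

Step 3
Reactants: 5 1,3-bis(methoxymethoxy)-2-(3-methylbut-2-en-1-yl)benzene
Product: 7 3,5-bis(methoxymethoxy)-4-(3-methylbut-2-en-1-yl)phenol, via arylboronate 6 (not isolated)
Conditions: [Ir(OMe)(cod)]2 (1.5 mol %), 4,4'-di-tert-butyl-2,2'-bipyridine (3 mol %), B2pin2 (0.6 equiv), THF, 65 °C; then aq. NaOH, 30% H2O2, 0 °C
Reagents that add atoms: hydrogen peroxide, OO; bis(pinacolato)diboron, CC1(C)OB(OC1(C)C)B1OC(C)(C)C(C)(C)O1 (its atoms are present in 6 only)
Why: Iridium-catalysed aromatic C–H borylation is governed by sterics and should reach only the ring hydrogen without an ortho substituent (meta to both MOM groups), and alkaline peroxide oxidation of the C–B bond then installs the third oxygen, so the phloroglucinol pattern arrives with its oxygens already differentiated and the first prenyl group fixed between the two MOM ethers.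

Step 4
Reactants: 7 3,5-bis(methoxymethoxy)-4-(3-methylbut-2-en-1-yl)phenol
Product: 8 2-[3,5-bis(methoxymethoxy)-4-(3-methylbut-2-en-1-yl)phenoxy]tetrahydro-2H-pyran
Conditions: 3,4-dihydro-2H-pyran (1.5 equiv), PPTS (5 mol %), CH2Cl2, rt
Reagents that add atoms: 3,4-dihydro-2H-pyran, C1=COCCC1
Why: Acid-catalysed addition of the phenol to the enol ether (tetrahydropyranylation) should give a mixed acetal that tolerates butyllithium, helps the neighbouring MOM group to direct lithiation (a bulky silyl ether would shield both ortho positions and could migrate from oxygen to carbon) and can be cleaved later without loss of MOM.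

Step 5
Reactants: 8 2-[3,5-bis(methoxymethoxy)-4-(3-methylbut-2-en-1-yl)phenoxy]tetrahydro-2H-pyran; 3 1-bromo-3-methylbut-2-ene
Product: 10 2-[3,5-bis(methoxymethoxy)-2,4-bis(3-methylbut-2-en-1-yl)phenoxy]tetrahydro-2H-pyran, via aryllithium 9 (not isolated)
Conditions: n-BuLi (1.2 equiv), TMEDA (1.2 equiv), THF, −20 to 0 °C; then CuBr·SMe2 (10 mol %), 3 (1.3 equiv), −78 °C to rt
Reagents that add atoms: none
Why: Directed ortho-metalation at one of the two equivalent ring hydrogens, each flanked by the tetrahydropyranyl acetal and a MOM ether, followed by copper-catalysed allylation with 3 should give the second prenyl group (future C8) with no regiochemical choice.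

Step 6
Reactants: 10 2-[3,5-bis(methoxymethoxy)-2,4-bis(3-methylbut-2-en-1-yl)phenoxy]tetrahydro-2H-pyran
Product: 12 2-[2-iodo-3,5-bis(methoxymethoxy)-4,6-bis(3-methylbut-2-en-1-yl)phenoxy]tetrahydro-2H-pyran, via aryllithium 11 (not isolated)
Conditions: n-BuLi (1.2 equiv), TMEDA (1.2 equiv), THF, −20 to 0 °C; then ICH2CH2I (1.3 equiv), −78 °C to rt
Reagents that add atoms: 1,2-diiodoethane, ICCI
Why: Directed ortho-metalation at the last ring hydrogen and iodine transfer from 1,2-diiodoethane to the aryllithium (with loss of ethene) should place iodine on the future C4a without an electrophilic iodinating agent that could attack the prenyl double bonds.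

Step 7
Reactants: 12 2-[2-iodo-3,5-bis(methoxymethoxy)-4,6-bis(3-methylbut-2-en-1-yl)phenoxy]tetrahydro-2H-pyran
Product: 13 2-iodo-3,5-bis(methoxymethoxy)-4,6-bis(3-methylbut-2-en-1-yl)phenol
Conditions: PPTS (10 mol %), MeOH, rt, dark
Reagents that add atoms: none
Why: Acid-catalysed transacetalisation with methanol should cleave the tetrahydropyranyl acetal through its stabilised cyclic oxocarbenium ion much faster than the MOM acetals, and pyridinium tosylate is too weak an acid to add the freed phenol to the adjacent prenyl group.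

Step 8
Reactants: 14 4-hydroxybenzaldehyde; 15 3-chloro-3-methylbut-1-yne
Product: 16 4-[(2-methylbut-3-yn-2-yl)oxy]benzaldehyde
Conditions: K2CO3 (2 equiv), KI (cat.), CuI (cat.), acetone, reflux
Reagents that add atoms: none
Why: Copper-assisted O-alkylation of the phenoxide with the tertiary propargylic chloride (Williamson-type etherification through a copper-stabilised propargyl cation) should give the aryl 1,1-dimethylpropargyl ether.

Step 9
Reactants: 16 4-[(2-methylbut-3-yn-2-yl)oxy]benzaldehyde
Product: 19 2,2-dimethyl-2H-chromene-6-carbaldehyde, via allenylphenol 17 (not isolated), via quinone methide 18 (not isolated)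
Conditions: N,N-diethylaniline, 190 °C
Reagents that add atoms: none
Why: A thermal aryl propargyl Claisen rearrangement ([3,3]) should give allenylphenol 17, whose [1,5]-hydrogen shift to quinone methide 18 and 6π oxa-electrocyclisation close the 2,2-dimethylpyran ring, the para-formyl group making both ortho positions equivalent.

Step 10
Reactants: 19 2,2-dimethyl-2H-chromene-6-carbaldehyde
Product: 20 6-ethynyl-2,2-dimethyl-2H-chromene
Conditions: dimethyl (1-diazo-2-oxopropyl)phosphonate (1.3 equiv), K2CO3 (2 equiv), MeOH, 0 °C to rt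
Reagents that add atoms: dimethyl (1-diazo-2-oxopropyl)phosphonate, COP(=O)(OC)C(=[N+]=[N-])C(C)=O
Why: Seyferth–Gilbert homologation in its Ohira–Bestmann form: methanolysis of the acetyl group releases the diazomethylphosphonate anion, which adds to the aldehyde, eliminates dimethyl phosphate and loses dinitrogen with a 1,2-hydrogen shift to give the terminal alkyne under conditions mild enough for the chromene.

Step 11
Reactants: 13 2-iodo-3,5-bis(methoxymethoxy)-4,6-bis(3-methylbut-2-en-1-yl)phenol; 20 6-ethynyl-2,2-dimethyl-2H-chromene (1.5 equiv); 21 carbon monoxide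
Product: 24 2-(2,2-dimethyl-2H-chromen-6-yl)-5,7-bis(methoxymethoxy)-6,8-bis(3-methylbut-2-en-1-yl)-4H-chromen-4-one, via ynone 22 (not isolated), via enaminone 23 (not isolated)
Conditions: PdCl2(dppf) (5 mol %), CO (20 bar), Et2NH (solvent), 120 °C, autoclave
Reagents that add atoms: diethylamine, CCNCC (its atoms are present in 23 only, not in 24)
Why: Zerovalent palladium, formed in the flask from PdCl2(dppf), should insert into the C4a–I bond of 13, CO inserts to give an aroylpalladium iodide, and amine-assisted transfer of the acetylide of 20 followed by reductive elimination gives ynone 22 (C4a–C4 and C4–C3). Diethylamine then adds to the ynone to give enaminone 23, and the free hydroxyl on C8a attacks C2 in a 6-endo-trig addition–elimination that expels the amine and closes pyranone ring C (O1–C2). The closest known reaction type is the carbonylative Sonogashira coupling and annulation of ortho-iodophenols with terminal arylalkynes in a secondary amine, which gives flavones. No stereocentre is formed. The step needs 6-endo closure to the flavone instead of 5-exo closure to an aurone, which the enaminone pathway in neat diethylamine secures, and CO insertion ahead of direct alkynylation, which the CO pressure, the absence of copper and the electron-rich, doubly ortho-substituted arylpalladium favour. Only one of the two oxygens that flank C4a is free, so O1 is unambiguous and the acetal on O5 is carried through.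

Step 12
Reactants: 24 2-(2,2-dimethyl-2H-chromen-6-yl)-5,7-bis(methoxymethoxy)-6,8-bis(3-methylbut-2-en-1-yl)-4H-chromen-4-one
Product: 25 (2S)-2-(2,2-dimethyl-2H-chromen-6-yl)-5,7-bis(methoxymethoxy)-6,8-bis(3-methylbut-2-en-1-yl)-2,3-dihydro-4H-chromen-4-one
Conditions: Cu(OAc)2·H2O (5 mol %), (S)-DTBM-SEGPHOS (5.5 mol %), (EtO)2MeSiH (3 equiv), t-BuOH (2 equiv), toluene, 0 °C to rt
Reagents that add atoms: none
Why: Asymmetric conjugate reduction by a bisphosphine-ligated copper hydride: hydride should be delivered to C2 of the vinylogous ester from the face left open by the chiral ligand (catalyst control, giving 2S), the copper enolate is protonated at C3 by tert-butanol and the silane regenerates the hydride, while the isolated prenyl alkenes and, at low temperature, the chromene alkene should stay untouched.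

Step 13
Reactants: 25 (2S)-2-(2,2-dimethyl-2H-chromen-6-yl)-5,7-bis(methoxymethoxy)-6,8-bis(3-methylbut-2-en-1-yl)-2,3-dihydro-4H-chromen-4-one
Product: 26 (2S)-2-(2,2-dimethyl-2H-chromen-6-yl)-5,7-dihydroxy-6,8-bis(3-methylbut-2-en-1-yl)-2,3-dihydro-4H-chromen-4-one (target, CNP0188949.1)
Conditions: 3 M aq. HCl, MeOH, 40 °C
Reagents that add atoms: none
Why: Acid-catalysed acetal cleavage (transacetalisation to dimethoxymethane) should free both phenols, the acetal on O5 leaving first because the new hydroxyl hydrogen-bonds to the C4 carbonyl, and the mild temperature is chosen so that neither prenyl–phenol cyclisation nor acid-mediated opening of ring C at the C2 stereocentre intervenes.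

Compound list

1 | resorcinol (benzene-1,3-diol) | Oc1cccc(O)c1 | starting material
2 | 1,3-bis(methoxymethoxy)benzene | COCOc1cccc(OCOC)c1 | intermediate
3 | 1-bromo-3-methylbut-2-ene (prenyl bromide) | CC(C)=CCBr | starting material
4 | [2,6-bis(methoxymethoxy)phenyl]lithium | [Li]c1c(OCOC)cccc1OCOC | intermediate (not isolated)
5 | 1,3-bis(methoxymethoxy)-2-(3-methylbut-2-en-1-yl)benzene | COCOc1cccc(OCOC)c1CC=C(C)C | intermediate
6 | 2-[3,5-bis(methoxymethoxy)-4-(3-methylbut-2-en-1-yl)phenyl]-4,4,5,5-tetramethyl-1,3,2-dioxaborolane | COCOc1cc(B2OC(C)(C)C(C)(C)O2)cc(OCOC)c1CC=C(C)C | intermediate (not isolated)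
7 | 3,5-bis(methoxymethoxy)-4-(3-methylbut-2-en-1-yl)phenol | COCOc1cc(O)cc(OCOC)c1CC=C(C)C | intermediate
8 | 2-[3,5-bis(methoxymethoxy)-4-(3-methylbut-2-en-1-yl)phenoxy]tetrahydro-2H-pyran (racemic) | COCOc1cc(OC2CCCCO2)cc(OCOC)c1CC=C(C)C | intermediate
9 | [2,4-bis(methoxymethoxy)-3-(3-methylbut-2-en-1-yl)-6-(tetrahydro-2H-pyran-2-yloxy)phenyl]lithium (racemic) | [Li]c1c(OC2CCCCO2)cc(OCOC)c(CC=C(C)C)c1OCOC | intermediate (not isolated)
10 | 2-[3,5-bis(methoxymethoxy)-2,4-bis(3-methylbut-2-en-1-yl)phenoxy]tetrahydro-2H-pyran (racemic) | CC(C)=CCc1c(OC2CCCCO2)cc(OCOC)c(CC=C(C)C)c1OCOC | intermediate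
11 | [2,4-bis(methoxymethoxy)-3,5-bis(3-methylbut-2-en-1-yl)-6-(tetrahydro-2H-pyran-2-yloxy)phenyl]lithium (racemic) | [Li]c1c(OCOC)c(CC=C(C)C)c(OCOC)c(CC=C(C)C)c1OC1CCCCO1 | intermediate (not isolated)
12 | 2-[2-iodo-3,5-bis(methoxymethoxy)-4,6-bis(3-methylbut-2-en-1-yl)phenoxy]tetrahydro-2H-pyran (racemic) | Ic1c(OCOC)c(CC=C(C)C)c(OCOC)c(CC=C(C)C)c1OC1CCCCO1 | intermediate
13 | 2-iodo-3,5-bis(methoxymethoxy)-4,6-bis(3-methylbut-2-en-1-yl)phenol | Oc1c(I)c(OCOC)c(CC=C(C)C)c(OCOC)c1CC=C(C)C | intermediate (precursor of the key step)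
14 | 4-hydroxybenzaldehyde | O=Cc1ccc(O)cc1 | starting material
15 | 3-chloro-3-methylbut-1-yne | C#CC(C)(C)Cl | starting material
16 | 4-[(2-methylbut-3-yn-2-yl)oxy]benzaldehyde | O=Cc1ccc(OC(C)(C)C#C)cc1 | intermediate
17 | 4-hydroxy-3-(3-methylbuta-1,2-dien-1-yl)benzaldehyde | O=Cc1ccc(O)c(C=C=C(C)C)c1 | intermediate (not isolated)
18 | 3-(3-methylbut-2-en-1-ylidene)-4-oxocyclohexa-1,5-diene-1-carbaldehyde (alkene geometry not defined) | O=CC1=CC(=CC=C(C)C)C(=O)C=C1 | intermediate (not isolated)
19 | 2,2-dimethyl-2H-chromene-6-carbaldehyde | O=Cc1ccc2c(c1)C=CC(C)(C)O2 | intermediate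
20 | 6-ethynyl-2,2-dimethyl-2H-chromene | C#Cc1ccc2c(c1)C=CC(C)(C)O2 | intermediate
21 | carbon monoxide | [C-]#[O+] | starting material
22 | 3-(2,2-dimethyl-2H-chromen-6-yl)-1-[2-hydroxy-4,6-bis(methoxymethoxy)-3,5-bis(3-methylbut-2-en-1-yl)phenyl]prop-2-yn-1-one | O=C(C#Cc1ccc2c(c1)C=CC(C)(C)O2)c1c(O)c(CC=C(C)C)c(OCOC)c(CC=C(C)C)c1OCOC | intermediate (not isolated)
23 | 3-(diethylamino)-3-(2,2-dimethyl-2H-chromen-6-yl)-1-[2-hydroxy-4,6-bis(methoxymethoxy)-3,5-bis(3-methylbut-2-en-1-yl)phenyl]prop-2-en-1-one (alkene geometry not defined) | CCN(CC)C(=CC(=O)c1c(O)c(CC=C(C)C)c(OCOC)c(CC=C(C)C)c1OCOC)c1ccc2c(c1)C=CC(C)(C)O2 | intermediate (not isolated)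
24 | 2-(2,2-dimethyl-2H-chromen-6-yl)-5,7-bis(methoxymethoxy)-6,8-bis(3-methylbut-2-en-1-yl)-4H-chromen-4-one | O=c1cc(-c2ccc3c(c2)C=CC(C)(C)O3)oc2c(CC=C(C)C)c(OCOC)c(CC=C(C)C)c(OCOC)c12 | intermediate (product of the key step)
25 | (2S)-2-(2,2-dimethyl-2H-chromen-6-yl)-5,7-bis(methoxymethoxy)-6,8-bis(3-methylbut-2-en-1-yl)-2,3-dihydro-4H-chromen-4-one | CC(C)=CCc1c(OCOC)c(CC=C(C)C)c2c(c1OCOC)C(=O)C[C@@H](c1ccc3c(c1)C=CC(C)(C)O3)O2 | intermediate
26 | (2S)-2-(2,2-dimethyl-2H-chromen-6-yl)-5,7-dihydroxy-6,8-bis(3-methylbut-2-en-1-yl)-2,3-dihydro-4H-chromen-4-one | CC(C)=CCc1c(O)c(CC=C(C)C)c2c(c1O)C(=O)C[C@@H](c1ccc3c(c1)C=CC(C)(C)O3)O2 | target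

Total step count: 13.
Longest linear sequence: 10 steps (steps 1 to 7, then 11 to 13); steps 8 to 10 make the alkyne in parallel.

Steps most likely to fail

Step 12. Hydride transfer to a hindered, electron-rich 2-aryl vinylogous ester may be slow, the ligand may discriminate the two faces poorly, and the copper enolate may open ring C by expelling the C8a phenoxide, which would erode the enantiomeric purity. Reduction of the styrene-like chromene alkene or of the C4 carbonyl may also compete. The fallback gives up catalyst control and resolves instead. It sets out from flavone 24. Conjugate reduction without a chiral ligand ([(Ph3P)CuH]6 (cat.), (EtO)2MeSiH, t-BuOH, toluene) should give racemic 2-(2,2-dimethyl-2H-chromen-6-yl)-5,7-bis(methoxymethoxy)-6,8-bis(3-methylbut-2-en-1-yl)-2,3-dihydro-4H-chromen-4-one F1. Preparative chromatography on a chiral stationary phase (amylose tris(3,5-dimethylphenylcarbamate), heptane/2-propanol) would then deliver 25 and the (2R)-enantiomer F2, which can be racemised with a catalytic amine base and resolved again. The fallback comes back to the route at 25.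

Step 11. Oxidative addition into a C–I bond flanked by two oxygen substituents may be slow, the aroylpalladium may be captured by diethylamine as an amide, the iodide may be reduced off, or alkynylation without CO may lead to a benzofuran. The fallback builds the same ynone without palladium or CO and sets out from 10 and 20. Alkyne 20 is deprotonated (n-BuLi, THF, −78 °C) and acylated with N-methoxy-N-methylcarbamoyl chloride to give 3-(2,2-dimethyl-2H-chromen-6-yl)-N-methoxy-N-methylprop-2-ynamide F3. Aryllithium 11, generated from 10 as in step 6, is added to this Weinreb amide at −78 °C and should give 3-(2,2-dimethyl-2H-chromen-6-yl)-1-[2,4-bis(methoxymethoxy)-3,5-bis(3-methylbut-2-en-1-yl)-6-(tetrahydro-2H-pyran-2-yloxy)phenyl]prop-2-yn-1-one F4. PPTS in MeOH then frees ynone 22, and Et2NH in EtOH at 40 °C closes ring C through enaminone 23. The fallback comes back to the route at 24.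

Step 13. Under acid, a freed hydroxyl on C5 or C7 may add to the neighbouring prenyl double bond, methanol may add to the chromene double bond, and ring C may open and reclose with partial loss of configuration at C2. The fallback moves the acidic unmasking to the achiral flavone and carries fluoride-labile groups through the reduction; it sets out from 24. Treatment of 24 with 3 M aq. HCl in MeOH, where by-products can be separated with no stereocentre at stake, should give 2-(2,2-dimethyl-2H-chromen-6-yl)-5,7-dihydroxy-6,8-bis(3-methylbut-2-en-1-yl)-4H-chromen-4-one F5. Silylation (TBSOTf, 2,6-lutidine, CH2Cl2) gives 5,7-bis(tert-butyldimethylsilyloxy)-2-(2,2-dimethyl-2H-chromen-6-yl)-6,8-bis(3-methylbut-2-en-1-yl)-4H-chromen-4-one F6. Copper hydride reduction as in step 12 gives (2S)-5,7-bis(tert-butyldimethylsilyloxy)-2-(2,2-dimethyl-2H-chromen-6-yl)-6,8-bis(3-methylbut-2-en-1-yl)-2,3-dihydro-4H-chromen-4-one F7. Buffered fluoride (HF·pyridine, pyridine, THF, 0 °C) then removes the silyl groups. The fallback comes back to the route at 26.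

Further compounds

F1 | step 12 | racemic 2-(2,2-dimethyl-2H-chromen-6-yl)-5,7-bis(methoxymethoxy)-6,8-bis(3-methylbut-2-en-1-yl)-2,3-dihydro-4H-chromen-4-one | CC(C)=CCc1c(OCOC)c(CC=C(C)C)c2c(c1OCOC)C(=O)CC(c1ccc3c(c1)C=CC(C)(C)O3)O2
F2 | step 12 | (2R)-2-(2,2-dimethyl-2H-chromen-6-yl)-5,7-bis(methoxymethoxy)-6,8-bis(3-methylbut-2-en-1-yl)-2,3-dihydro-4H-chromen-4-one | CC(C)=CCc1c(OCOC)c(CC=C(C)C)c2c(c1OCOC)C(=O)C[C@H](c1ccc3c(c1)C=CC(C)(C)O3)O2
F3 | step 11 | 3-(2,2-dimethyl-2H-chromen-6-yl)-N-methoxy-N-methylprop-2-ynamide | CON(C)C(=O)C#Cc1ccc2c(c1)C=CC(C)(C)O2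
F4 | step 11 | 3-(2,2-dimethyl-2H-chromen-6-yl)-1-[2,4-bis(methoxymethoxy)-3,5-bis(3-methylbut-2-en-1-yl)-6-(tetrahydro-2H-pyran-2-yloxy)phenyl]prop-2-yn-1-one (racemic) | O=C(C#Cc1ccc2c(c1)C=CC(C)(C)O2)c1c(OC2CCCCO2)c(CC=C(C)C)c(OCOC)c(CC=C(C)C)c1OCOC
F5 | step 13 | 2-(2,2-dimethyl-2H-chromen-6-yl)-5,7-dihydroxy-6,8-bis(3-methylbut-2-en-1-yl)-4H-chromen-4-one | O=c1cc(-c2ccc3c(c2)C=CC(C)(C)O3)oc2c(CC=C(C)C)c(O)c(CC=C(C)C)c(O)c12
F6 | step 13 | 5,7-bis(tert-butyldimethylsilyloxy)-2-(2,2-dimethyl-2H-chromen-6-yl)-6,8-bis(3-methylbut-2-en-1-yl)-4H-chromen-4-one | O=c1cc(-c2ccc3c(c2)C=CC(C)(C)O3)oc2c(CC=C(C)C)c(O[Si](C)(C)C(C)(C)C)c(CC=C(C)C)c(O[Si](C)(C)C(C)(C)C)c12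
F7 | step 13 | (2S)-5,7-bis(tert-butyldimethylsilyloxy)-2-(2,2-dimethyl-2H-chromen-6-yl)-6,8-bis(3-methylbut-2-en-1-yl)-2,3-dihydro-4H-chromen-4-one | CC(C)=CCc1c(O[Si](C)(C)C(C)(C)C)c(CC=C(C)C)c2c(c1O[Si](C)(C)C(C)(C)C)C(=O)C[C@@H](c1ccc3c(c1)C=CC(C)(C)O3)O2
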